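(The readings were generated by integration for substances that don't exist; the scatter is artificial.)

I had no constants for this flask, so I turned each run into a single time and let that time do the reckoning.

| flask | substrate | partner | free catalyst | time |
|---|---|---|---|---|
| autumn | 50.0 mM | 55.0 mM | 5.00 mM |  |
| dusk | 50.0 mM | 55.0 mM | 15.0 mM |  |
| dawn | 100 mM | 55.0 mM | 5.00 mM |  |
| winter | 50.0 mM | 28.0 mM | 5.00 mM |  |
| spring | 17.0 mM | 18.0 mM | 5.00 mM | 140 min |

- autumn run (time / min: [product] / mM): 11: 3.18; 32: 8.51; 62: 14.49; 98: 20.13; 140: 24.90
- dusk run (time / min: [product] / mM): 11: 11.20; 32: 24.09; 62: 33.51; 98: 38.68; 140: 42.60
- dawn run (time / min: [product] / mM): 11: 5.70; 32: 14.40; 62: 23.62; 98: 31.66; 140: 37.85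
- winter run (time / min: [product] / mM): 11: 2.07; 32: 5.10; 62: 8.39; 98: 11.83; 140: 15.08

(scatter of a reading: 0.2 mM)

* order of the initial rate in [partner], near the charge of the autumn run, the rate being that where two percent of its substrate are product
* order of the initial rate in [free catalyst], near the charge of the autumn run, the rate being that where two percent of its substrate are product
* product in the spring run at 140 min, as a share of the substrate charged

- Overall: substrate + partner -> product, with free catalyst as catalyst.
- Constant volume, constant temperature.
- What is held in complexes is read along with the free species.
- An order is taken over about fifteen percent of the charge, up and down.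

I took each run as first order in substrate and first order in partner, and integrated that law up to its last reading to get an apparent rate constant. The second-order time of a run is the inverse of this constant at spring's substrate charge, where substrate is the limiting reagent. It came to 537 min in dawn, 477 min in autumn and 437 min in winter. So the time was longer in dawn than in autumn and shorter in winter. In dawn, autumn and winter, which share a catalyst charge, I read it as rising with the summed charge of substrate and partner, which as a fraction of autumn's is 1.48 in dawn, 0.743 in winter and 0.333 in spring.

Spring's fraction is smaller than winter's, so I expected its time to lie below winter's, and winter's time unchanged gave my floor, a share of 25.5%. The line through dawn and winter rises 137 min per whole autumn charge. Its intercept, 336 min, gave my ceiling of 30.9%. At spring's own fraction the line reads 381 min, so I committed to 28.2%. The same slope gave me a partner order of 0.850. Dusk's time of 97.8 min against autumn's gave an average catalyst order between their charges of 1.44.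

The forecast gave 0.55 in partner, 1.2 in catalyst and 31% for spring, with the remark “The rate looks saturating”. Its share stood at my ceiling, and both its orders were lower than mine.

The spring run gave 28.3% of its substrate as product at 140 min. Near the autumn charge, the initial-rate orders came to 0.83 in partner and 1.5 in free catalyst.

    2 free catalyst ⇌ catalyst dimer, settled at all times (3260 /M)
    catalyst dimer + substrate + partner → product + catalyst dimer (120.0 /M²/min)
    substrate + partner ⇌ idle substrate-reagent adduct, settled at all times (6.680 /M)
    free catalyst + impurity → spent catalyst

Parking substrate and partner as idle substrate-reagent adduct moved the readings by 25 times the scatter, root mean square. Dawn's time of 537 min put the product at a quarter of the dawn substrate charge at 64.6 min, and the dawn run reached that amount at 67.3 min.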